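The plan rests on disconnecting the lactone between its carbonyl carbon C2 and the benzyl-bearing carbon C3. A radical carboxyarylation of a homoallylic O-aryl thionocarbonate closes the oxolanone ring by 5-exo-trig attack of the thiocarbonyl-derived carbon radical on a vinyl group. In the same operation it shifts the guaiacyl ring from oxygen to the exocyclic methylene by 1,4-aryl migration. The step exploits the C2(=O)–C3–CH2–aryl array of the lactone and sets C3 trans to C4. The precursor is an acyclic thionocarbonate built from an Evans syn-aldol diol; it carries the future benzyl arene as an aryloxy group and the aroyl ketone as its carbinol.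

Key step: step 6

Remark: lactone atoms are numbered O1, C2 (carbonyl), C3 (benzyl-bearing), C4 (aroyl-bearing), C5. (S)-4-Benzyloxazolidin-2-one, crotonyl chloride, O-benzylvanillin and 4-(benzyloxy)-3-methoxyphenol are assumed to be purchased.

Step 1
Reactants: 1 (S)-4-benzyloxazolidin-2-one; 2 (E)-but-2-enoyl chloride
Product: 4 (S)-4-benzyl-3-[(E)-but-2-enoyl]oxazolidin-2-one, via N-lithio oxazolidinone 3 (not isolated)
Conditions: n-BuLi, THF, −78 °C; then 2, −78 to 0 °C
Reagents that add atoms: none
Why: N-acylation of the lithiated Evans auxiliary by the acid chloride is fast at low temperature and leaves the auxiliary stereocenter untouched.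

Step 2
Reactants: 4 (S)-4-benzyl-3-[(E)-but-2-enoyl]oxazolidin-2-one; 5 4-(benzyloxy)-3-methoxybenzaldehyde
Product: 7 (S)-4-benzyl-3-[(2S,3S)-3-[4-(benzyloxy)-3-methoxyphenyl]-2-ethenyl-3-hydroxypropanoyl]oxazolidin-2-one (syn-aldol adduct), via Z-dibutylboron dienolate 6 (not isolated)
Conditions: Bu2BOTf, Et3N, CH2Cl2, −78 to 0 °C; then 5, −78 to 0 °C; pH 7 buffer, MeOH, H2O2, 0 °C
Reagents that add atoms: none
Why: Evans boron syn-aldol reaction, in which γ-deprotonation gives the Z dienolate that should react at its α-carbon through a Zimmerman–Traxler chair on the face away from the auxiliary benzyl group, setting both new centers (2S,3S) and placing the vinyl group next to the future C4.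

Step 3
Reactants: 7 syn-aldol adduct
Product: 8 (1S,2R)-1-[4-(benzyloxy)-3-methoxyphenyl]-2-ethenylpropane-1,3-diol
Conditions: LiBH4, MeOH (2 equiv), THF, 0 °C; aq. NH4Cl
Reagents that add atoms: none
Why: Reductive cleavage of the N-acyl oxazolidinone by LiBH4 should give the primary alcohol without enolization, so the vinyl-bearing center is kept (its descriptor changes to R only through substituent priority) and the auxiliary is recovered.

Step 4
Reactants: 9 4-(benzyloxy)-3-methoxyphenol
Product: 10 O-[4-(benzyloxy)-3-methoxyphenyl] carbonochloridothioate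
Conditions: CSCl2 (1.1 equiv), aq. NaOH (1.0 equiv), CHCl3, 0 °C
Reagents that add atoms: thiophosgene, S=C(Cl)Cl
Why: Schotten–Baumann O-thioacylation of the phenoxide with a slight excess of thiophosgene should stop at the aryl chlorothionoformate.

Step 5
Reactants: 8 (1S,2R)-1-[4-(benzyloxy)-3-methoxyphenyl]-2-ethenylpropane-1,3-diol; 10 O-[4-(benzyloxy)-3-methoxyphenyl] carbonochloridothioate
Product: 11 O-[4-(benzyloxy)-3-methoxyphenyl] O-[(2R,3S)-3-[4-(benzyloxy)-3-methoxyphenyl]-2-ethenyl-3-hydroxypropyl] carbonothioate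
Conditions: 10 (1.05 equiv), pyridine, CH2Cl2, −20 to 0 °C
Reagents that add atoms: none
Why: Chemoselective thionocarbonate formation (O-thioacylation) at the primary hydroxyl is expected because the secondary benzylic hydroxyl is flanked by the aryl ring and the branched carbon and reacts far more slowly at low temperature.

Step 6
Reactants: 11 O-aryl O-homoallyl thionocarbonate
Product: 12 (3R,4R)-3-[4-(benzyloxy)-3-methoxybenzyl]-4-[(S)-[4-(benzyloxy)-3-methoxyphenyl](hydroxy)methyl]oxolan-2-one
Conditions: (TMS)3SiH (1.5 equiv) and AIBN (0.3 equiv) by syringe pump over 8 h, benzene (0.01 M), 80 °C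
Reagents that add atoms: none
Why: Radical carboxyarylation: the silyl radical adds to sulfur of the C=S group, the resulting dioxy(silylthio)methyl radical attacks the internal vinyl carbon, the primary radical so formed adds to the ipso carbon of the O-aryl ring through a five-membered spiro transition state, and C–O scission followed by loss of the silylthiyl radical (which takes hydrogen from the silane and carries the chain) leaves the lactone carbonyl. The closest known reaction type is the silane-mediated carboxyarylation of homoallylic O-aryl thionocarbonates to α-benzyl-γ-butyrolactones. The oxolanone ring closes in the 5-exo-trig mode. The new stereocenter C3 is controlled by the existing C4 center: in the chair-like Beckwith–Houk transition state the CH(OH)Ar substituent sits pseudo-equatorial, so the new CH2 and the C4 side chain should end up trans, (3R,4R). The step needs 5-exo over 6-endo closure and ipso attack over hydrogen transfer or ortho attack; the monosubstituted vinyl acceptor, the five-membered spiro geometry and the low stationary silane concentration should secure this. Any cis isomer would be removed by chromatography here, where C4 is not yet enolizable.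

Step 7
Reactants: 12 hydroxy lactone
Product: 13 (3R,4R)-4-[4-(benzyloxy)-3-methoxybenzoyl]-3-[4-(benzyloxy)-3-methoxybenzyl]oxolan-2-one
Conditions: Dess–Martin periodinane, NaHCO3, CH2Cl2, 0 °C to rt
Reagents that add atoms: none
Why: Dess–Martin oxidation of the secondary benzylic alcohol under buffered conditions should give the aryl ketone, removing the carbinol stereocenter while the trans (thermodynamically preferred) ring centers are not exposed to base.

Step 8
Reactants: 13 bis(benzyl ether) keto lactone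
Product: 14 (3R,4R)-4-(4-hydroxy-3-methoxybenzoyl)-3-(4-hydroxy-3-methoxybenzyl)oxolan-2-one
Conditions: H2 (1 atm), Pd/C (10%), EtOAc, rt
Reagents that add atoms: none
Why: Catalytic hydrogenolysis of the two aryl benzyl ethers under neutral conditions should free both phenols without reducing the electron-rich aryl ketone or the lactone and without touching either stereocenter.

Compound list
1 | (S)-4-benzyloxazolidin-2-one | O=C1N[C@@H](Cc2ccccc2)CO1 | starting material
2 | (E)-but-2-enoyl chloride (crotonyl chloride) | C/C=C/C(Cl)=O | starting material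
3 | N-lithio oxazolidinone, lithium (S)-4-benzyl-2-oxooxazolidin-3-ide | [Li]N1[C@@H](Cc2ccccc2)COC1=O | intermediate (not isolated)
4 | (S)-4-benzyl-3-[(E)-but-2-enoyl]oxazolidin-2-one | C/C=C/C(=O)N1[C@@H](Cc2ccccc2)COC1=O | intermediate
5 | 4-(benzyloxy)-3-methoxybenzaldehyde (O-benzylvanillin) | COc1cc(C=O)ccc1OCc1ccccc1 | starting material
6 | Z-dibutylboron dienolate of 4 | C=C/C=C(\OB(CCCC)CCCC)N1[C@@H](Cc2ccccc2)COC1=O | intermediate (not isolated)
7 | (S)-4-benzyl-3-[(2S,3S)-3-[4-(benzyloxy)-3-methoxyphenyl]-2-ethenyl-3-hydroxypropanoyl]oxazolidin-2-one | O=C(N1[C@@H](Cc2ccccc2)COC1=O)[C@@H](C=C)[C@H](O)c1ccc(OCc2ccccc2)c(OC)c1 | intermediate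
8 | (1S,2R)-1-[4-(benzyloxy)-3-methoxyphenyl]-2-ethenylpropane-1,3-diol | OC[C@@H](C=C)[C@H](O)c1ccc(OCc2ccccc2)c(OC)c1 | intermediate
9 | 4-(benzyloxy)-3-methoxyphenol | COc1cc(O)ccc1OCc1ccccc1 | starting material
10 | O-[4-(benzyloxy)-3-methoxyphenyl] carbonochloridothioate | COc1cc(OC(=S)Cl)ccc1OCc1ccccc1 | intermediate
11 | O-[4-(benzyloxy)-3-methoxyphenyl] O-[(2R,3S)-3-[4-(benzyloxy)-3-methoxyphenyl]-2-ethenyl-3-hydroxypropyl] carbonothioate | COc1cc(OC(=S)OC[C@@H](C=C)[C@H](O)c2ccc(OCc3ccccc3)c(OC)c2)ccc1OCc1ccccc1 | intermediate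
12 | (3R,4R)-3-[4-(benzyloxy)-3-methoxybenzyl]-4-[(S)-[4-(benzyloxy)-3-methoxyphenyl](hydroxy)methyl]oxolan-2-one | COc1cc(C[C@H]2C(=O)OC[C@@H]2[C@H](O)c2ccc(OCc3ccccc3)c(OC)c2)ccc1OCc1ccccc1 | intermediate
13 | (3R,4R)-4-[4-(benzyloxy)-3-methoxybenzoyl]-3-[4-(benzyloxy)-3-methoxybenzyl]oxolan-2-one | COc1cc(C[C@H]2C(=O)OC[C@@H]2C(=O)c2ccc(OCc3ccccc3)c(OC)c2)ccc1OCc1ccccc1 | intermediate
14 | (3R,4R)-4-(4-hydroxy-3-methoxybenzoyl)-3-(4-hydroxy-3-methoxybenzyl)oxolan-2-one | COc1cc(C[C@H]2C(=O)OC[C@@H]2C(=O)c2ccc(O)c(OC)c2)ccc1O | target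

Total step count: 8
Longest linear sequence: 7 steps (1, 2, 3, 5, 6, 7, 8); step 4 is a one-step branch.

Steps most likely to fail

Step 6. The cyclized primary radical may take hydrogen from the silane before the aryl group is transferred, may attack the ortho instead of the ipso position, or the ring closure may show poor facial selectivity. The fallback sets out from 8 and comes back at 12. Diol 8 would be acylated at the primary hydroxyl with methyl chlorooxoacetate (2,4,6-collidine, CH2Cl2, −78 °C) to give methyl (2R,3S)-3-[4-(benzyloxy)-3-methoxyphenyl]-2-ethenyl-3-hydroxypropyl oxalate F1. CsOH (1 equiv, THF/H2O, 0 °C) should hydrolyse this to caesium 2-{[(2R,3S)-3-[4-(benzyloxy)-3-methoxyphenyl]-2-ethenyl-3-hydroxypropyl]oxy}-2-oxoacetate F2. Irradiation of F2 (blue LEDs, dioxane/DMSO, rt) with 1-(benzyloxy)-4-bromo-2-methoxybenzene (COc1cc(Br)ccc1OCc1ccccc1), Ir[dF(CF3)ppy]2(dtbbpy)PF6, NiBr2·glyme and 4,4′-di-tert-butyl-2,2′-bipyridine should oxidize the oxalate to the alkoxycarbonyl radical with loss of CO2. That radical should close the same C2–C3 bond 5-exo-trig, and the primary radical would be arylated at nickel (alkoxycarbonyl radical cyclization–cross-coupling cascade) to give 12.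

Step 5. The secondary hydroxyl may compete for the chlorothionoformate, or the mono-thionocarbonate may close onto the neighbouring hydroxyl with loss of the aryloxy group. The fallback sets out from 7 and comes back at 12. Aldol adduct 7 would be silylated (TBSOTf, 2,6-lutidine, CH2Cl2, 0 °C) to (S)-4-benzyl-3-[(2S,3S)-3-[4-(benzyloxy)-3-methoxyphenyl]-3-[(tert-butyldimethylsilyl)oxy]-2-ethenylpropanoyl]oxazolidin-2-one F3. Reduction (LiBH4, MeOH, THF, 0 °C) should give (2R,3S)-3-[4-(benzyloxy)-3-methoxyphenyl]-3-[(tert-butyldimethylsilyl)oxy]-2-ethenylpropan-1-ol F4. Its only hydroxyl would be thioacylated with 10 (pyridine, DMAP, CH2Cl2) to O-[4-(benzyloxy)-3-methoxyphenyl] O-[(2R,3S)-3-[4-(benzyloxy)-3-methoxyphenyl]-3-[(tert-butyldimethylsilyl)oxy]-2-ethenylpropyl] carbonothioate F5. The carboxyarylation of step 6 ((TMS)3SiH, AIBN, benzene, 80 °C) should then give (3R,4R)-3-[4-(benzyloxy)-3-methoxybenzyl]-4-[(S)-[4-(benzyloxy)-3-methoxyphenyl][(tert-butyldimethylsilyl)oxy]methyl]oxolan-2-one F6. HF·pyridine (THF, 0 °C) would remove the silyl group to give 12.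

Step 8. The aryl ketone may be reduced, or its benzylic C–O bond hydrogenolysed, along with the benzyl ethers. The fallback sets out from 13 and comes back at 14. It replaces hydrogenolysis by Lewis-acid ether cleavage with a cation scavenger: BCl3 and pentamethylbenzene, CH2Cl2, −78 °C, which should cleave the benzyl ethers and spare the aryl methyl ethers, the ketone and the lactone. New compounds on this way: none F0.

Further compounds
F1 | step 6 | methyl (2R,3S)-3-[4-(benzyloxy)-3-methoxyphenyl]-2-ethenyl-3-hydroxypropyl oxalate | COC(=O)C(=O)OC[C@@H](C=C)[C@H](O)c1ccc(OCc2ccccc2)c(OC)c1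
F2 | step 6 | caesium 2-{[(2R,3S)-3-[4-(benzyloxy)-3-methoxyphenyl]-2-ethenyl-3-hydroxypropyl]oxy}-2-oxoacetate | [Cs+].[O-]C(=O)C(=O)OC[C@@H](C=C)[C@H](O)c1ccc(OCc2ccccc2)c(OC)c1
F3 | step 5 | (S)-4-benzyl-3-[(2S,3S)-3-[4-(benzyloxy)-3-methoxyphenyl]-3-[(tert-butyldimethylsilyl)oxy]-2-ethenylpropanoyl]oxazolidin-2-one | O=C(N1[C@@H](Cc2ccccc2)COC1=O)[C@@H](C=C)[C@H](O[Si](C)(C)C(C)(C)C)c1ccc(OCc2ccccc2)c(OC)c1
F4 | step 5 | (2R,3S)-3-[4-(benzyloxy)-3-methoxyphenyl]-3-[(tert-butyldimethylsilyl)oxy]-2-ethenylpropan-1-ol | OC[C@@H](C=C)[C@H](O[Si](C)(C)C(C)(C)C)c1ccc(OCc2ccccc2)c(OC)c1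
F5 | step 5 | O-[4-(benzyloxy)-3-methoxyphenyl] O-[(2R,3S)-3-[4-(benzyloxy)-3-methoxyphenyl]-3-[(tert-butyldimethylsilyl)oxy]-2-ethenylpropyl] carbonothioate | COc1cc(OC(=S)OC[C@@H](C=C)[C@H](O[Si](C)(C)C(C)(C)C)c2ccc(OCc3ccccc3)c(OC)c2)ccc1OCc1ccccc1
F6 | step 5 | (3R,4R)-3-[4-(benzyloxy)-3-methoxybenzyl]-4-[(S)-[4-(benzyloxy)-3-methoxyphenyl][(tert-butyldimethylsilyl)oxy]methyl]oxolan-2-one | COc1cc(C[C@H]2C(=O)OC[C@@H]2[C@H](O[Si](C)(C)C(C)(C)C)c2ccc(OCc3ccccc3)c(OC)c2)ccc1OCc1ccccc1
F0 | step 8 | none | none
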